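The theta run cannot have spent its whole partner charge on starting material: 14 mM was charged, and its plateau of 12.0% target accounts for 1.20 mM. So I let the second substrate take the rest of the partner, one to one, and asked whether partner, as limiting reagent, stops each run.

| flask | starting material | second substrate | partner | free catalyst | added ligand | impurity | remark | time |
|---|---|---|---|---|---|---|---|---|
| theta | 10 mM | 20 mM | 14 mM | 22 µM | 16 µM | 7 µM | run made earlier |  |
| epsilon | 10 mM | 20 mM | 22 mM | 22 µM | 16 µM | 7 µM | run made earlier |  |
| zeta | 10 mM | 20 mM | 10 mM | 22 µM | 16 µM | 3.5 µM | run made earlier |  |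
| flask | 10 mM | 20.0 mM | 10.0 mM | 22 µM | 16 µM | 7.0 µM |  | 4.0 d |

| run | time / d | starting material / % | target / % |
|---|---|---|---|
| theta | 0.333 | 91.0 | 8.6 |
| theta | 0.500 | 89.7 | 10.8 |
| theta | 0.833 | 88.3 | 11.7 |
| theta | 1.67 | 88.2 | 11.7 |
| theta | 2.50 | 88.3 | 12.6 |
| theta | 4.00 | 87.9 | 11.9 |
| epsilon | 0.625 | 77.7 | 21.3 |
| epsilon | 1.25 | 72.1 | 28.5 |
| epsilon | 2.08 | 69.1 | 29.7 |
| epsilon | 2.50 | 69.7 | 30.8 |
| epsilon | 3.00 | 69.2 | 30.4 |
| epsilon | 4.00 | 67.9 | 31.3 |
| zeta | 0.833 | 92.4 | 6.1 |
| zeta | 1.67 | 93.6 | 5.8 |
| zeta | 2.50 | 92.9 | 6.6 |
| zeta | 3.00 | 94.5 | 6.4 |
| zeta | 4.00 | 93.4 | 6.7 |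

(each reading ± 0.5 percentage points)

* which holds at 4.0 d: what has brought the reaction to rest, or that it has not come to rest (it is still moving / all of the starting material has reacted / the partner has run out first / forward and back rates have come level / no working catalyst is left)
* part of the starting material gone at 4.0 d
* the target standing at 4.0 d, as a percentage of the starting material charged

- the reaction counts as stopped when no species that holds the starting material changes by six tenths of a point or more over the second half of the time

The readings gave me a ladder of times. Zeta and theta were flat by 0.833 d, epsilon by 2.08 d, and the asked 4.0 d lay later still. So I expected the flask on its plateau, with the competition for partner over.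

I weighed that competition from the symmetric case. If partner liked both substrates equally, they would shrink together, and the target would take 33.3% of the partner at zeta's charges. Zeta's mean target was 6.32%. I defined the selectivity factor S as the logarithm of the fraction of starting material left over the logarithm of the fraction of second substrate left, with S = 1 as the symmetric case, and read it from zeta as 0.103. Theta gave 0.125. Epsilon, with a plateau of 30.5%, gave 0.124. Per mM, then, partner took second substrate about ten times as fast. S compares two rates on one catalyst, so I took the impurity to cancel from it. The flask has zeta's substrate and partner charges, so I committed to 6.32% target, with partner gone.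

The forecast said no working catalyst is left, with 6.2% gone and 6% target: “This points to catalyst death, with partner protecting the catalyst.”

The flask gave this ending: the partner has run out first, with 6.29% gone and 6.27% target.

    starting material + free catalyst ⇌ catalyst intermediate A (K = 42.0 /M, k = 19.0 /M/s)
    free catalyst + added ligand ⇌ idle complex, settled at all times (K = 17000 /M)
    free catalyst + impurity → spent catalyst (k = 440 /M/s)
    partner + catalyst intermediate A → free catalyst + target (k = 1.00 /M/s)
    partner + catalyst intermediate B → free catalyst + second product (k = 11.0 /M/s)
    second substrate + free catalyst ⇌ catalyst intermediate B (K = 130 /M, k = 2.50 /M/s)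

At 4.00 d the partner stood at 0% of its charge, while starting material stood at 94%. With 53% of the second substrate left, S came to 0.103, against 0.103 from zeta. A neighbour flask, charged with 8.0 mM of second substrate, ended with 4.7% of it. There S promised 27.0% target, and that neighbour flask stood at 21.7%.

The data stem from a simulated flask on assumed constants, and the scatter is random.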